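Everything rests on cutting the two peroxide C–O bonds, C3–O2 and C5–O1, of the 1,2-dioxolane (ring O1–O2–C3–C4–C5). C3 and C5 each carry a methyl group and a CH2–C arm, arms trans, so with equal arms the core has a C2 axis through C4 and the O–O midpoint. The key step inserts one H2O2 between the tertiary carbons of C2-symmetric (R,R)-bis(2-methyloxetan-2-yl)methane by two invertive openings, closing the ring, setting both stereocentres and freeing two homotopic 2-hydroxyethyl arms. The bis-oxetane comes from a two-directional Sharpless epoxidation.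

Key step: step 10

Remark on the chemistry: the acetal carbon of 9, 10 and 11 forms as a mixture of epimers (drawn without a descriptor) and is removed in step 8; anhydrous ethereal H2O2 (15) is assumed to be made by extracting the commercial aqueous reagent into Et2O and drying.

Step 1
Reactants: 1 prop-2-yn-1-ol (propargyl alcohol); 2 4-chlorobut-2-yn-1-ol
Product: 3 hepta-2,5-diyne-1,7-diol
Conditions: CuI (1.0 equiv), NaI (1.0 equiv), K2CO3 (1.5 equiv), DMF, rt; aq. NH4Cl
Reagents that add atoms: none
Why: Copper-mediated coupling of a terminal alkyne with a propargylic halide under carbonate base, the standard entry to skipped diynes, in which the copper acetylide of 1 substitutes the iodide-activated propargylic CH2 carbon of 2 and both free hydroxyl groups are tolerated.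

Step 2
Reactants: 3 hepta-2,5-diyne-1,7-diol
Product: 5 (2Z,5Z)-3,5-diiodohepta-2,5-diene-1,7-diol, via cyclic bis(alkenyl)alanate 4 (not isolated)
Conditions: NaAlH2(OCH2CH2OMe)2 (3.2 equiv), THF, 0 °C → rt; then I2 (4 equiv), THF, −78 → 0 °C; aq. Na2S2O3, aq. KNaC4H4O6
Reagents that add atoms: iodine, II; sodium bis(2-methoxyethoxy)aluminium dihydride, [Na+].COCCO[AlH2-]OCCOC (its sodium, aluminium and alkoxy groups are held in 4 only)
Why: Hydroxyl-directed trans-hydroalumination of propargylic alcohols, in which each aluminium-bound alkoxide delivers hydride to C2 (C6) and aluminium ends on C3 (C5) in a five-membered alkenylalanate whose C–Al bond iodine cleaves with retention, so that iodine sits cis to CH2OH in both (Z)-iodoalkenes.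

Step 3
Reactants: 5 (2Z,5Z)-3,5-diiodohepta-2,5-diene-1,7-diol
Product: 6 (2E,5E)-3,5-dimethylhepta-2,5-diene-1,7-diol
Conditions: Me2CuLi (6 equiv, from MeLi and CuI), Et2O, 0 °C; aq. NH4Cl/NH3
Reagents that add atoms: lithium dimethylcuprate, [Li+].C[Cu-]C
Why: Cross-coupling of an alkenyl iodide with a Gilman cuprate replaces each iodine by methyl with retention of alkene geometry, so the methyl groups end cis to CH2OH and both trisubstituted alkenes are E, while the excess cuprate absorbs the two hydroxyl protons.

Step 4
Reactants: 6 (2E,5E)-3,5-dimethylhepta-2,5-diene-1,7-diol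
Product: 7 [(2S,3S)-3-{[(2S,3S)-3-(hydroxymethyl)-2-methyloxiran-2-yl]methyl}-3-methyloxiran-2-yl]methanol
Conditions: Ti(OiPr)4 (0.2 equiv), L-(+)-diethyl tartrate (0.26 equiv), t-BuOOH (4 equiv), 4 Å sieves, CH2Cl2, −20 °C; citric acid in acetone/Et2O, filtration (non-aqueous work-up)
Reagents that add atoms: tert-butyl hydroperoxide, CC(C)(C)OO
Why: Two-directional Sharpless asymmetric epoxidation, in which the catalyst from Ti(OiPr)4 and L-(+)-diethyl tartrate delivers oxygen to the same enantioface of each 3,3-disubstituted (E)-allylic alcohol and so sets all four epoxide carbons as S, while the doubled reagent control should enrich the C2-symmetric product and turn the minor mode into a separable meso-type diastereomer.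

Step 5
Reactants: 7 the bis-epoxy diol
Product: 8 (3R,5R)-3,5-dimethylheptane-1,3,5,7-tetraol
Conditions: NaAlH2(OCH2CH2OMe)2 (4.5 equiv), THF, 0 °C → rt; Na2SO4·10H2O, filtration
Reagents that add atoms: none
Why: Hydroxyl-directed hydride opening of 2,3-epoxy alcohols, in which the alkoxide-bound aluminium hydride attacks C2 (also the less substituted epoxide carbon) to give 1,3-diols, so the tertiary C–O bonds and their configuration are not touched.

Step 6
Reactants: 8 (3R,5R)-3,5-dimethylheptane-1,3,5,7-tetraol
Product: 9 (3R)-3-methyl-4-[(4R)-4-methyl-2-phenyl-1,3-dioxan-4-yl]butane-1,3-diol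
Conditions: PhCH(OMe)2 (1.0 equiv), camphorsulfonic acid (cat.), DMF, rt, reduced pressure; Et3N; bis-acetal and recovered 8 re-equilibrated
Reagents that add atoms: benzaldehyde dimethyl acetal, COC(OC)c1ccccc1
Why: Acid-catalysed transacetalisation closes a 1,3-dioxane on one primary/tertiary 1,3-diol unit (the tertiary/tertiary pair would need two syn-axial substituents) and thereby masks the far tertiary hydroxyl, which would otherwise take the next ring closure through a six-membered pathway, without touching a chain stereocentre.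

Step 7
Reactants: 9 the mono-benzylidene acetal
Product: 11 (4R)-4-methyl-4-{[(2R)-2-methyloxetan-2-yl]methyl}-2-phenyl-1,3-dioxane, via primary tosylate 10 (not isolated)
Conditions: n-BuLi (1.0 equiv), THF, 0 °C; TsCl (1.0 equiv), 0 °C; n-BuLi (1.05 equiv), 0 → 60 °C
Reagents that add atoms: 4-methylbenzenesulfonyl chloride, Cc1ccc(cc1)S(=O)(=O)Cl (retained only in 10)
Why: One-pot Williamson oxetane synthesis, in which the primary lithium alkoxide is sulfonylated selectively and the tertiary alkoxide then displaces the tosylate in a 4-exo-tet closure that breaks no bond at the carbinol carbon and so keeps its R configuration.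

Step 8
Reactants: 11 the oxetane benzylidene acetal
Product: 12 (3R)-3-methyl-4-[(2R)-2-methyloxetan-2-yl]butane-1,3-diol
Conditions: H2 (1 atm), Pd(OH)2/C, EtOAc, rt
Reagents that add atoms: none
Why: Hydrogenolysis of the benzylic C–O bonds removes the benzylidene acetal under neutral conditions, so the acid-sensitive 2,2-disubstituted oxetane never meets acid next to a free diol.

Step 9
Reactants: 12 the oxetane diol
Product: 14 (R,R)-bis(2-methyloxetan-2-yl)methane, via primary tosylate 13 (not isolated)
Conditions: n-BuLi (1.0 equiv), THF, 0 °C; TsCl (1.0 equiv), 0 °C; n-BuLi (1.05 equiv), 0 → 60 °C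
Reagents that add atoms: 4-methylbenzenesulfonyl chloride, Cc1ccc(cc1)S(=O)(=O)Cl (retained only in 13)
Why: The same one-pot tosylation and 4-exo-tet Williamson closure, now with the first oxetane inert to alkoxide and the only free alkoxide next to the leaving group, completes the C2-symmetric bis-oxetane with retention at the second carbinol carbon.

Step 10
Reactants: 14 (R,R)-bis(2-methyloxetan-2-yl)methane; 15 hydrogen peroxide
Product: 17 2,2'-[(3S,5S)-3,5-dimethyl-1,2-dioxolane-3,5-diyl]di(ethan-1-ol), via hydroperoxy alcohol 16 (not isolated)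
Conditions: H2O2 (1.3 equiv, anhydrous, in Et2O), Me3SiOTf (0.3 equiv), Et2O (dilute), −78 → −20 °C; aq. NaHCO3
Reagents that add atoms: none
Why: Proposed new method: Me3SiOTf (or the triflic acid it releases with H2O2) turns one oxetane into an oxonium ion, and H2O2 displaces the ring oxygen at the tertiary carbon from the rear in a strain-driven, SN2-like substitution inside a tight ion pair, giving hydroperoxy alcohol 16 with inversion. The terminal oxygen of that tethered hydroperoxide then opens the second activated oxetane at its tertiary carbon by a 5-exo-tet closure, again with inversion, which makes the second peroxide C–O bond and closes the 1,2-dioxolane ring. The closest known reaction types are the Lewis acid-promoted perhydrolysis of 2,2-disubstituted oxetanes to 3-hydroperoxy alcohols with inversion and the ring closure of hydroperoxides onto tethered oxetanes or epoxides; joining the two in one pot on a bis-oxetane is the untested part. Both new stereocentres, C3 and C5, are substrate-controlled, each being the stereospecific inverse of a carbinol centre fixed by the reagent-controlled epoxidation of step 4, so (R,R)-14 should give (S,S)-17 with the arms trans, and any leakage through an open cation should appear as the separable cis diastereomer and not as the enantiomer. In the second opening the hydroperoxide must beat both the freed primary hydroxyl (six-membered ether) and a second molecule of H2O2, which the five-membered transition state, the alpha-effect of the OOH group, the near-stoichiometric H2O2 and the dilution should secure. Because 14 is C2-symmetric with two strained tertiary electrophilic carbons, either oxetane may react first and the two hydroxyethyl arms of 17 are homotopic.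

Step 11
Reactants: 17 the dioxolane diol
Product: 18 2-[(3S,5S)-5-(2-{[tert-butyl(diphenyl)silyl]oxy}ethyl)-3,5-dimethyl-1,2-dioxolan-3-yl]ethan-1-ol
Conditions: t-BuPh2SiCl (1.0 equiv), imidazole, CH2Cl2, 0 °C; recovered 17 resubmitted, bis-silyl ether returned to 17 with Bu4NF
Reagents that add atoms: tert-butyl(chloro)diphenylsilane, CC(C)(C)[Si](Cl)(c1ccccc1)c1ccccc1
Why: Monosilylation of a primary alcohol, in which the C2 axis makes the two arms homotopic so that either one gives the same mono-ether and no stereocentre is involved.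

Step 12
Reactants: 18 the mono-silyl ether
Product: 19 2-[(3R,5S)-5-(2-{[tert-butyl(diphenyl)silyl]oxy}ethyl)-3,5-dimethyl-1,2-dioxolan-3-yl]acetaldehyde
Conditions: TEMPO (0.1 equiv), PhI(OAc)2 (1.2 equiv), CH2Cl2, rt
Reagents that add atoms: none
Why: Oxoammonium (TEMPO/PhI(OAc)2) oxidation of the primary alcohol stops at the aldehyde under anhydrous, base-free conditions that spare the dialkyl peroxide and give the beta-peroxy aldehyde no base for elimination.

Step 13
Reactants: 20 (8-bromooctyl)benzene
Product: 21 triphenyl(8-phenyloctyl)phosphonium bromide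
Conditions: PPh3, MeCN, reflux
Reagents that add atoms: triphenylphosphine, c1ccc(cc1)P(c1ccccc1)c1ccccc1
Why: SN2 quaternisation of triphenylphosphine by the unhindered primary alkyl bromide.

Step 14
Reactants: 19 the aldehyde; 21 triphenyl(8-phenyloctyl)phosphonium bromide
Product: 23 tert-butyl(2-{(3S,5S)-3,5-dimethyl-5-[(2Z)-10-phenyldec-2-en-1-yl]-1,2-dioxolan-3-yl}ethoxy)diphenylsilane, via phosphonium ylide 22 (not isolated)
Conditions: 21 (1.3 equiv), NaN(SiMe3)2 (1.25 equiv), THF, −78 °C; then 19, −78 → 0 °C
Reagents that add atoms: none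
Why: Wittig olefination with a non-stabilised ylide, which should add to the aldehyde at −78 °C faster than it enolises it, giving mainly the Z alkene, whose geometry is irrelevant because it is reduced next.

Step 15
Reactants: 23 the alkene
Product: 24 tert-butyl{2-[(3S,5S)-3,5-dimethyl-5-(10-phenyldecyl)-1,2-dioxolan-3-yl]ethoxy}diphenylsilane
Conditions: KO2CN=NCO2K, AcOH, MeOH/CH2Cl2, 0 °C → rt
Reagents that add atoms: none
Why: Diimide reduction transfers H2 to the C=C bond in a concerted syn fashion and, unlike metal-catalysed hydrogenation, leaves the O–O bond alone.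

Step 16
Reactants: 24 the saturated silyl ether
Product: 25 2-[(3S,5S)-3,5-dimethyl-5-(10-phenyldecyl)-1,2-dioxolan-3-yl]ethan-1-ol
Conditions: Bu4NF, THF, 0 °C → rt
Reagents that add atoms: none
Why: Fluoride-induced cleavage of the silyl ether (driven by the Si–F bond) is tolerated by a peroxide whose carbons carry no hydrogen.

Step 17
Reactants: 25 the primary alcohol
Product: 26 andavadoic acid
Conditions: TEMPO (0.2 equiv), PhI(OAc)2 (2.5 equiv), MeCN/H2O (1:1), rt
Reagents that add atoms: water, O
Why: TEMPO/PhI(OAc)2 oxidation in aqueous acetonitrile takes the primary alcohol through the aldehyde hydrate to the carboxylic acid without touching the peroxide or either quaternary stereocentre.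

Compound list
1 | prop-2-yn-1-ol (propargyl alcohol) | C#CCO | starting material
2 | 4-chlorobut-2-yn-1-ol | OCC#CCCl | starting material
3 | hepta-2,5-diyne-1,7-diol | OCC#CCC#CCO | intermediate
4 | disodium bis(oxa-aluminacyclopentene) alanate from 3, aluminium on C3 and C5, two 2-methoxyethoxy groups on each aluminium | [Na+].[Na+].COCCO[Al-]1(OCCOC)OCC=C1CC1=CCO[Al-]1(OCCOC)OCCOC | intermediate (not isolated)
5 | (2Z,5Z)-3,5-diiodohepta-2,5-diene-1,7-diol | OC/C=C(I)/C/C(I)=C/CO | intermediate
6 | (2E,5E)-3,5-dimethylhepta-2,5-diene-1,7-diol | OC/C=C(C)/C/C(C)=C/CO | intermediate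
7 | [(2S,3S)-3-{[(2S,3S)-3-(hydroxymethyl)-2-methyloxiran-2-yl]methyl}-3-methyloxiran-2-yl]methanol | OC[C@@H]1O[C@@]1(C)C[C@]1(C)O[C@H]1CO | intermediate
8 | (3R,5R)-3,5-dimethylheptane-1,3,5,7-tetraol | C[C@@](O)(CCO)C[C@@](O)(C)CCO | intermediate
9 | (3R)-3-methyl-4-[(4R)-4-methyl-2-phenyl-1,3-dioxan-4-yl]butane-1,3-diol (either configuration at the acetal carbon) | C[C@@](O)(CCO)C[C@@]1(C)CCOC(c2ccccc2)O1 | intermediate
10 | (3R)-3-hydroxy-3-methyl-4-[(4R)-4-methyl-2-phenyl-1,3-dioxan-4-yl]butyl 4-methylbenzenesulfonate | C[C@@](O)(CCOS(=O)(=O)c1ccc(C)cc1)C[C@@]1(C)CCOC(c2ccccc2)O1 | intermediate (not isolated)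
11 | (4R)-4-methyl-4-{[(2R)-2-methyloxetan-2-yl]methyl}-2-phenyl-1,3-dioxane (either configuration at the acetal carbon) | C[C@@]1(CCO1)C[C@@]1(C)CCOC(c2ccccc2)O1 | intermediate
12 | (3R)-3-methyl-4-[(2R)-2-methyloxetan-2-yl]butane-1,3-diol | C[C@@]1(CCO1)C[C@@](O)(C)CCO | intermediate
13 | (3R)-3-hydroxy-3-methyl-4-[(2R)-2-methyloxetan-2-yl]butyl 4-methylbenzenesulfonate | C[C@@]1(CCO1)C[C@@](O)(C)CCOS(=O)(=O)c1ccc(C)cc1 | intermediate (not isolated)
14 | (R,R)-bis(2-methyloxetan-2-yl)methane | C[C@@]1(CCO1)C[C@@]2(C)CCO2 | intermediate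
15 | hydrogen peroxide | OO | starting material
16 | (3S)-3-hydroperoxy-3-methyl-4-[(2R)-2-methyloxetan-2-yl]butan-1-ol | C[C@](OO)(CCO)C[C@@]1(C)CCO1 | intermediate (not isolated)
17 | 2,2'-[(3S,5S)-3,5-dimethyl-1,2-dioxolane-3,5-diyl]di(ethan-1-ol) | C[C@]1(CCO)C[C@](C)(CCO)OO1 | intermediate
18 | 2-[(3S,5S)-5-(2-{[tert-butyl(diphenyl)silyl]oxy}ethyl)-3,5-dimethyl-1,2-dioxolan-3-yl]ethan-1-ol | C[C@]1(CCO)C[C@](C)(CCO[Si](c2ccccc2)(c2ccccc2)C(C)(C)C)OO1 | intermediate
19 | 2-[(3R,5S)-5-(2-{[tert-butyl(diphenyl)silyl]oxy}ethyl)-3,5-dimethyl-1,2-dioxolan-3-yl]acetaldehyde | C[C@]1(CC=O)C[C@](C)(CCO[Si](c2ccccc2)(c2ccccc2)C(C)(C)C)OO1 | intermediate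
20 | (8-bromooctyl)benzene | BrCCCCCCCCc1ccccc1 | starting material
21 | triphenyl(8-phenyloctyl)phosphonium bromide | [Br-].c1ccccc1CCCCCCCC[P+](c1ccccc1)(c1ccccc1)c1ccccc1 | intermediate
22 | triphenyl(8-phenyloctylidene)phosphorane | c1ccccc1CCCCCCCC=P(c1ccccc1)(c1ccccc1)c1ccccc1 | intermediate (not isolated)
23 | tert-butyl(2-{(3S,5S)-3,5-dimethyl-5-[(2Z)-10-phenyldec-2-en-1-yl]-1,2-dioxolan-3-yl}ethoxy)diphenylsilane | C[C@]1(C/C=C\CCCCCCCc2ccccc2)C[C@](C)(CCO[Si](c2ccccc2)(c2ccccc2)C(C)(C)C)OO1 | intermediate
24 | tert-butyl{2-[(3S,5S)-3,5-dimethyl-5-(10-phenyldecyl)-1,2-dioxolan-3-yl]ethoxy}diphenylsilane | C[C@]1(CCCCCCCCCCc2ccccc2)C[C@](C)(CCO[Si](c2ccccc2)(c2ccccc2)C(C)(C)C)OO1 | intermediate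
25 | 2-[(3S,5S)-3,5-dimethyl-5-(10-phenyldecyl)-1,2-dioxolan-3-yl]ethan-1-ol | C[C@]1(CCCCCCCCCCc2ccccc2)C[C@](C)(CCO)OO1 | intermediate
26 | andavadoic acid, 2-[(3R,5S)-3,5-dimethyl-5-(10-phenyldecyl)-1,2-dioxolan-3-yl]acetic acid | C[C@]1(CCCCCCCCCCc2ccccc2)C[C@](C)(CC(=O)O)OO1 | target

Total step count: 17. Longest linear sequence: 16 steps (steps 1–12 and 14–17; step 13 is a one-step side branch).

Steps most likely to fail

Step 10 (proposed new method). The second ring opening may be taken over by the freed primary hydroxyl (six-membered ether) or by a second molecule of H2O2, and ionisation of an activated oxetane ahead of substitution would erode the trans relationship. The fallback makes the two peroxide C–O bonds in separate, known reactions (oxetane perhydrolysis, then cycloperoxymercuration of an alkene); it sets out from 6 and comes back at 18. Diol 6 is monosilylated (NaH, then t-BuPh2SiCl, THF) to (2E,5E)-7-{[tert-butyl(diphenyl)silyl]oxy}-3,5-dimethylhepta-2,5-dien-1-ol F1. Sharpless epoxidation of its one free allylic alcohol (Ti(OiPr)4, L-(+)-diethyl tartrate, t-BuOOH, −20 °C) should give the (2S,3S)-epoxy alcohol F2, and NaAlH2(OCH2CH2OMe)2 should open it to the (3S)-1,3-diol F3. The one-pot closure (n-BuLi, TsCl, n-BuLi), through the primary tosylate F4, gives the (2S)-oxetane F5. Perhydrolysis with H2O2/Me3SiOTf in Et2O at −78 °C, with inversion, gives the (3R)-hydroperoxy alcohol F6. Hg(OAc)2 in CH2Cl2 then closes the dioxolane by 5-exo cycloperoxymercuration onto the trisubstituted alkene, giving the acetoxymercurio dioxolane F7, and NaBH4/NaOH removes the mercury to give 18. This ring closure is not expected to be face-selective, so 18 would have to be separated from its C5 epimer.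

Step 2. The twofold hydroalumination may stop after one alkyne, the aluminium alkoxides and hydride may shift the acidic bis-propargylic CH2 group into allenes, and protonation of an alkenyl–aluminium bond before iodination would lose an iodine. The fallback replaces anti-hydrometalation, iodination and cuprate coupling by one syn-carbometalation and compensates the opposite alkene geometry with the enantiomeric tartrate; it sets out from 3 and comes back at 8. Fe(acac)3-catalysed addition of MeMgBr (THF, −78 → 0 °C) to the propargylic alkoxides of 3 delivers methyl syn to the alkyne carbon remote from oxygen and, after protonation, should give (2Z,5Z)-3,5-dimethylhepta-2,5-diene-1,7-diol F8. Two-directional Sharpless epoxidation with Ti(OiPr)4, D-(−)-diethyl tartrate and t-BuOOH then attacks the opposite enantioface, which on the Z alkenes builds the same configuration at the methyl-bearing carbons, and should give the (2R,3S),(2R,3S)-bis-epoxy diol F9. NaAlH2(OCH2CH2OMe)2 opens F9 at its CH carbons, as in step 5, to give 8.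

Step 14. The basic ylide may enolise the beta-peroxy aldehyde, after which beta-elimination would open the dioxolane in competition with carbonyl addition. The fallback reverses the polarity so that the carbanion sits two carbons from the peroxide carbon and cannot eliminate it (Julia–Kocienski olefination); it sets out from 18 and comes back at 24. Mitsunobu thioetherification of 18 (1-phenyl-1H-tetrazole-5-thiol, PPh3, DIAD) gives the tetrazolyl sulfide F10, which (NH4)6Mo7O24/H2O2 oxidises to the sulfone F11. Bromide 20 is converted by a Kornblum-type oxidation (N-methylmorpholine N-oxide, DMSO) into 8-phenyloctanal F12. Metalation of F11 with KN(SiMe3)2 (DME, −60 °C) and addition of F12 should give the (E)-alkene F13, which the diimide conditions of step 15 reduce to 24.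

Further compounds
F1 | step 10 | (2E,5E)-7-{[tert-butyl(diphenyl)silyl]oxy}-3,5-dimethylhepta-2,5-dien-1-ol | OC/C=C(C)/C/C(C)=C/CO[Si](c1ccccc1)(c1ccccc1)C(C)(C)C
F2 | step 10 | {(2S,3S)-3-[(2E)-4-{[tert-butyl(diphenyl)silyl]oxy}-2-methylbut-2-en-1-yl]-3-methyloxiran-2-yl}methanol | OC[C@@H]1O[C@@]1(C)C/C(C)=C/CO[Si](c1ccccc1)(c1ccccc1)C(C)(C)C
F3 | step 10 | (3S,5E)-7-{[tert-butyl(diphenyl)silyl]oxy}-3,5-dimethylhept-5-ene-1,3-diol | C[C@@](O)(CCO)C/C(C)=C/CO[Si](c1ccccc1)(c1ccccc1)C(C)(C)C
F4 | step 10 | primary 4-methylbenzenesulfonate of F3 (not isolated) | C[C@@](O)(CCOS(=O)(=O)c1ccc(C)cc1)C/C(C)=C/CO[Si](c1ccccc1)(c1ccccc1)C(C)(C)C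
F5 | step 10 | tert-butyl({(2E)-3-methyl-4-[(2S)-2-methyloxetan-2-yl]but-2-en-1-yl}oxy)diphenylsilane | C[C@@]1(CCO1)C/C(C)=C/CO[Si](c1ccccc1)(c1ccccc1)C(C)(C)C
F6 | step 10 | (3R,5E)-7-{[tert-butyl(diphenyl)silyl]oxy}-3-hydroperoxy-3,5-dimethylhept-5-en-1-ol | C[C@](OO)(CCO)C/C(C)=C/CO[Si](c1ccccc1)(c1ccccc1)C(C)(C)C
F7 | step 10 | acetoxymercurio precursor of 18 (HgOAc on the arm carbon next to C5, that carbon unassigned) | C[C@]1(CCO)C[C@](C)(C([Hg]OC(C)=O)CO[Si](c2ccccc2)(c2ccccc2)C(C)(C)C)OO1
F8 | step 2 | (2Z,5Z)-3,5-dimethylhepta-2,5-diene-1,7-diol | OC/C=C(C)\C/C(C)=C\CO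
F9 | step 2 | [(2R,3S)-3-{[(2S,3R)-3-(hydroxymethyl)-2-methyloxiran-2-yl]methyl}-3-methyloxiran-2-yl]methanol | OC[C@H]1O[C@@]1(C)C[C@]1(C)O[C@@H]1CO
F10 | step 14 | 1-phenyl-1H-tetrazol-5-yl sulfide of 18 (sulfur in place of the hydroxyl oxygen, ring stereocentres unchanged) | C[C@]1(CCSc2nnnn2-c2ccccc2)C[C@](C)(CCO[Si](c2ccccc2)(c2ccccc2)C(C)(C)C)OO1
F11 | step 14 | 1-phenyl-1H-tetrazol-5-yl sulfone from F10 | C[C@]1(CCS(=O)(=O)c2nnnn2-c2ccccc2)C[C@](C)(CCO[Si](c2ccccc2)(c2ccccc2)C(C)(C)C)OO1
F12 | step 14 | 8-phenyloctanal | O=CCCCCCCCc1ccccc1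
F13 | step 14 | (2E)-isomer of alkene 23 | C[C@]1(C/C=C/CCCCCCCc2ccccc2)C[C@](C)(CCO[Si](c2ccccc2)(c2ccccc2)C(C)(C)C)OO1
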